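**Retrosynthetic overview**
1. C12–OAc and C7=C8 come last: acetylation/E1cB of the aldol adduct of an (S)-2-chloro-4-hydroxy-4-octenylcyclopentenone with methyl (5Z)-7-oxohept-5-enoate (made by Wittig reaction).
2. The chloro hydroxy enone comes from hydride reduction and acid transposition of a 2-chloro-3-ethoxy-5-hydroxy-5-octenylcyclopent-2-enone.
3. Key disconnection, C12–O: catalytic enantioconvergent α′-hydroxylation of the racemic α′-alkylated vinylogous ester; this sets the only stereocentre.
4. C12–C13 by enolate alkylation with 1-bromooct-2-yne, C10–Cl by N-chlorosuccinimide, 14Z by semihydrogenation.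
5. Rings: the single carbocycle is bought as 3-ethoxycyclopent-2-en-1-one; no ring is formed in the route.

Positions are cited with prostanoid numbering (C1 = ester carbon, ring = C8–C12, C12 = carbinol carbon).
Assumption: the facial sense of the new hydroxylation cannot be predicted; the route is written for the catalyst, cinchoninium or cinchonidinium salt, that screening shows to give 10.

**Route**

Step 1
Reactants: 1 3-ethoxycyclopent-2-en-1-one; 2 1-bromooct-2-yne
Product: 4 3-ethoxy-5-(oct-2-yn-1-yl)cyclopent-2-en-1-one (racemic), via lithium enolate 3 (not isolated)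
Conditions: LiN(i-Pr)2 (1.05 equiv), THF, −78 °C; then 2, DMPU, −78 to −20 °C
Reagents that add atoms: none
Why: Kinetic deprotonation of the vinylogous ester occurs at the α′ carbon and the enolate displaces the propargylic bromide by SN2 (Stork–Danheiser α′-alkylation); the new centre is racemic and is erased in step 4.

Step 2
Reactants: 4 3-ethoxy-5-(oct-2-yn-1-yl)cyclopent-2-en-1-one
Product: 5 2-chloro-3-ethoxy-5-(oct-2-yn-1-yl)cyclopent-2-en-1-one (racemic)
Conditions: N-chlorosuccinimide (1.05 equiv), CH2Cl2, 0 °C to rt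
Reagents that add atoms: N-chlorosuccinimide, O=C1CCC(=O)N1Cl
Why: C2 of a 3-alkoxy enone is an enol-ether β-carbon and is chlorinated selectively by the mild Cl+ donor (electrophilic α-halogenation of a vinylogous ester); the internal alkyne is inert.

Step 3
Reactants: 5 2-chloro-3-ethoxy-5-(oct-2-yn-1-yl)cyclopent-2-en-1-one
Product: 6 2-chloro-3-ethoxy-5-[(2Z)-oct-2-en-1-yl]cyclopent-2-en-1-one (racemic)
Conditions: H2 (1 atm), Pd/CaCO3 poisoned with Pb(OAc)2, quinoline, EtOAc, rt
Reagents that add atoms: none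
Why: Lindlar semihydrogenation adds H2 syn to the alkyne and stops at the (Z)-alkene; the push-pull C=C and the vinylic C–Cl are not reduced on the poisoned catalyst.

Step 4
Reactants: 6 2-chloro-3-ethoxy-5-[(2Z)-oct-2-en-1-yl]cyclopent-2-en-1-one
Product: 10 (5S)-2-chloro-3-ethoxy-5-hydroxy-5-[(2Z)-oct-2-en-1-yl]cyclopent-2-en-1-one, via lithium enolate 7 (not isolated), via silyl dienol ether 8 (not isolated), via silyl ether 9 (not isolated)
Conditions: LiN(i-Pr)2 (1.1 equiv), THF, −78 °C; Me3SiCl, −78 to −40 °C; pentane, cold filtration; then O-allyl-N-(9-anthracenylmethyl)cinchoninium or -cinchonidinium phenoxide (10 mol %; the pseudoenantiomer that gives (S)-10), (±)-trans-2-(phenylsulfonyl)-3-phenyloxaziridine (1.3 equiv), toluene/CH2Cl2, −60 °C; then citric acid, MeOH, 0 °C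
Reagents that add atoms: 2-(phenylsulfonyl)-3-phenyloxaziridine, O=S(=O)(c1ccccc1)N1OC1c1ccccc1
Why: Proposed new method: enantioconvergent, chiral-ammonium-catalysed oxygen-atom transfer to a silyl dienol ether (asymmetric enolate oxidation). The phenoxide desilylates achiral 8 to a contact ion pair of the planar dienolate with the chiral cation, which shields one face. C12 then attacks the oxaziridine oxygen (SN2 at O, loss of the sulfonylimine) and forms the C12–O bond as (S). The resulting ammonium tertiary alkoxide takes Me3Si from the next molecule of 8, giving 9 and regenerating the ion pair, so both enantiomers of 6 converge; the neutral silyl ether does not react with the oxaziridine at −60 °C. Closest known reaction types: chiral quaternary ammonium phenoxide- or fluoride-catalysed aldol and Michael additions of silyl enolates, phase-transfer α-hydroxylation of ketones, and stoichiometric oxaziridine hydroxylation of metal enolates.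

Step 5
Reactants: 10 (5S)-2-chloro-3-ethoxy-5-hydroxy-5-[(2Z)-oct-2-en-1-yl]cyclopent-2-en-1-one
Product: 12 (4S)-2-chloro-4-hydroxy-4-[(2Z)-oct-2-en-1-yl]cyclopent-2-en-1-one, via allylic diol 11 (not isolated)
Conditions: i-Bu2AlH (3.0 equiv), CH2Cl2, −78 °C; then 1 M HCl, THF, 0 °C to rt
Reagents that add atoms: water, O
Why: 1,2-Reduction of the vinylogous-ester carbonyl and acid hydrolysis with allylic transposition (Stork–Danheiser sequence) move the carbonyl to C9 and leave chlorine on the enone α-carbon; the quaternary C12 centre is not touched.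

Step 6
Reactants: 13 methyl 5-bromopentanoate
Product: 14 (5-methoxy-5-oxopentyl)triphenylphosphonium bromide
Conditions: PPh3 (1.05 equiv), MeCN, reflux
Reagents that add atoms: triphenylphosphine, c1ccc(cc1)P(c1ccccc1)c1ccccc1
Why: SN2 quaternisation of the primary bromide gives the phosphonium salt.

Step 7
Reactants: 14 (5-methoxy-5-oxopentyl)triphenylphosphonium bromide; 15 glycolaldehyde dimer (1,4-dioxane-2,5-diol)
Product: 17 methyl (5Z)-7-hydroxyhept-5-enoate, via phosphorus ylide 16 (not isolated)
Conditions: 14 (2.2 equiv), NaN(SiMe3)2 (2.1 equiv), THF, −78 to 0 °C; then 15 (0.5 equiv, one aldehyde equivalent), −78 °C to rt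
Reagents that add atoms: none
Why: Wittig olefination with a non-stabilised ylide under lithium-free conditions gives the (Z)-alkene through the cis-oxaphosphetane; the dimer opens to glycolaldehyde alkoxide in the basic medium, one extra equivalent of ylide serving as base.

Step 8
Reactants: 17 methyl (5Z)-7-hydroxyhept-5-enoate
Product: 18 methyl (5Z)-7-oxohept-5-enoate
Conditions: Dess–Martin periodinane (1.2 equiv), CH2Cl2, 0 °C, 30 min; used at once
Reagents that add atoms: none
Why: Dess–Martin oxidation converts the allylic alcohol to the enal under near-neutral, cold conditions that keep the (Z)-geometry.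

Step 9
Reactants: 12 (4S)-2-chloro-4-hydroxy-4-[(2Z)-oct-2-en-1-yl]cyclopent-2-en-1-one; 18 methyl (5Z)-7-oxohept-5-enoate
Product: 20 methyl (5Z)-7-{(5S)-3-chloro-5-hydroxy-5-[(2Z)-oct-2-en-1-yl]-2-oxocyclopent-3-en-1-yl}-7-hydroxyhept-5-enoate (diastereomer mixture), via dilithium dianion 19 (not isolated)
Conditions: LiN(i-Pr)2 (2.1 equiv), THF, −78 °C; then 18 (1.2 equiv), −78 °C, 20 min; AcOH quench at −78 °C
Reagents that add atoms: none
Why: The alkoxide–enolate dianion (C8 is the only enolisable position and the alkoxide cannot be expelled) adds 1,2 to the enal (aldol addition); the C7 and C8 centres form as a mixture that is erased in step 10, and C12 is untouched.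

Step 10
Reactants: 20 methyl (5Z)-7-{(5S)-3-chloro-5-hydroxy-5-[(2Z)-oct-2-en-1-yl]-2-oxocyclopent-3-en-1-yl}-7-hydroxyhept-5-enoate
Product: 23 methyl (5Z,7E)-7-{(5R)-5-(acetyloxy)-3-chloro-5-[(2Z)-oct-2-en-1-yl]-2-oxocyclopent-3-en-1-ylidene}hept-5-enoate, via C7 acetate 21 (not isolated), via dienone alcohol 22 (not isolated)
Conditions: Ac2O (10 equiv), 4-(dimethylamino)pyridine (0.3 equiv), pyridine, 0 °C to rt
Reagents that add atoms: acetic anhydride, CC(=O)OC(C)=O
Why: Acetylation makes the C7 oxygen a leaving group β to the ketone, so E1cB elimination gives the cross-conjugated dienone (aldol condensation completed), with 7E expected as the major isomer and any 7Z removed by chromatography. Loss of the C12 oxygen would give an antiaromatic cyclopentadienone and does not compete, and the tertiary hydroxyl is then acetylated by nucleophilic catalysis (Steglich-type acylation) with C12 unchanged; its descriptor changes from S to R only because C8 becomes sp2.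

**Compound list**
1 | 3-ethoxycyclopent-2-en-1-one | CCOC1=CC(=O)CC1 | starting material
2 | 1-bromooct-2-yne | CCCCCC#CCBr | starting material
3 | lithium 4-ethoxycyclopenta-1,4-dien-1-olate | [Li+].[O-]C1=CCC(OCC)=C1 | intermediate
4 | 3-ethoxy-5-(oct-2-yn-1-yl)cyclopent-2-en-1-one (racemic) | CCCCCC#CCC1CC(OCC)=CC1=O | intermediate
5 | 2-chloro-3-ethoxy-5-(oct-2-yn-1-yl)cyclopent-2-en-1-one (racemic) | CCCCCC#CCC1CC(OCC)=C(Cl)C1=O | intermediate
6 | 2-chloro-3-ethoxy-5-[(2Z)-oct-2-en-1-yl]cyclopent-2-en-1-one (racemic) | CCCCC/C=C\CC1CC(OCC)=C(Cl)C1=O | intermediate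
7 | lithium 5-chloro-4-ethoxy-2-[(2Z)-oct-2-en-1-yl]cyclopenta-1,4-dien-1-olate | [Li+].[O-]C1=C(C/C=C\CCCCC)CC(OCC)=C1Cl | intermediate
8 | 3-chloro-4-ethoxy-1-[(2Z)-oct-2-en-1-yl]-2-[(trimethylsilyl)oxy]cyclopenta-1,3-diene | CCCCC/C=C\CC1=C(O[Si](C)(C)C)C(Cl)=C(OCC)C1 | intermediate
9 | (5S)-2-chloro-3-ethoxy-5-[(2Z)-oct-2-en-1-yl]-5-[(trimethylsilyl)oxy]cyclopent-2-en-1-one | CCCCC/C=C\C[C@@]1(O[Si](C)(C)C)C(=O)C(Cl)=C(OCC)C1 | intermediate
10 | (5S)-2-chloro-3-ethoxy-5-hydroxy-5-[(2Z)-oct-2-en-1-yl]cyclopent-2-en-1-one | CCCCC/C=C\C[C@@]1(O)C(=O)C(Cl)=C(OCC)C1 | intermediate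
11 | (1S)-3-chloro-4-ethoxy-1-[(2Z)-oct-2-en-1-yl]cyclopent-3-ene-1,2-diol (both C2 epimers) | CCCCC/C=C\C[C@@]1(O)C(O)C(Cl)=C(OCC)C1 | intermediate
12 | (4S)-2-chloro-4-hydroxy-4-[(2Z)-oct-2-en-1-yl]cyclopent-2-en-1-one | CCCCC/C=C\C[C@@]1(O)C=C(Cl)C(=O)C1 | intermediate
13 | methyl 5-bromopentanoate | COC(=O)CCCCBr | starting material
14 | (5-methoxy-5-oxopentyl)triphenylphosphonium bromide | COC(=O)CCCC[P+](c1ccccc1)(c1ccccc1)c1ccccc1.[Br-] | intermediate
15 | glycolaldehyde dimer (1,4-dioxane-2,5-diol) | OC1COC(O)CO1 | starting material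
16 | methyl 5-(triphenyl-λ5-phosphanylidene)pentanoate | COC(=O)CCCC=P(c1ccccc1)(c1ccccc1)c1ccccc1 | intermediate
17 | methyl (5Z)-7-hydroxyhept-5-enoate | COC(=O)CCC/C=C\CO | intermediate
18 | methyl (5Z)-7-oxohept-5-enoate | COC(=O)CCC/C=C\C=O | intermediate
19 | dilithium (3S)-5-chloro-3-oxido-3-[(2Z)-oct-2-en-1-yl]cyclopenta-1,4-dien-1-olate | [Li+].[Li+].CCCCC/C=C\C[C@@]1([O-])C=C(Cl)C([O-])=C1 | intermediate
20 | methyl (5Z)-7-{(5S)-3-chloro-5-hydroxy-5-[(2Z)-oct-2-en-1-yl]-2-oxocyclopent-3-en-1-yl}-7-hydroxyhept-5-enoate (mixture at C7 and C8) | CCCCC/C=C\C[C@@]1(O)C=C(Cl)C(=O)C1C(O)/C=C\CCCC(=O)OC | intermediate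
21 | methyl (5Z)-7-(acetyloxy)-7-{(5S)-3-chloro-5-hydroxy-5-[(2Z)-oct-2-en-1-yl]-2-oxocyclopent-3-en-1-yl}hept-5-enoate (mixture at C7 and C8) | CCCCC/C=C\C[C@@]1(O)C=C(Cl)C(=O)C1C(OC(C)=O)/C=C\CCCC(=O)OC | intermediate
22 | methyl (5Z,7E)-7-{(5R)-3-chloro-5-hydroxy-5-[(2Z)-oct-2-en-1-yl]-2-oxocyclopent-3-en-1-ylidene}hept-5-enoate | CCCCC/C=C\C[C@@]1(O)C=C(Cl)C(=O)/C1=C/C=C\CCCC(=O)OC | intermediate
23 | methyl (5Z,7E)-7-{(5R)-5-(acetyloxy)-3-chloro-5-[(2Z)-oct-2-en-1-yl]-2-oxocyclopent-3-en-1-ylidene}hept-5-enoate | CCCCC/C=C\C[C@@]1(OC(C)=O)C=C(Cl)C(=O)/C1=C/C=C\CCCC(=O)OC | target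

**Totals and risks**
Total step count: 10. Longest linear sequence: 7 (steps 1–5, 9, 10); steps 6–8 are the aldehyde branch.

Step 4 (the new hydroxylation): turnover by silyl transfer, the level of enantioselectivity and its sense are unproven, and silyl dienol ether 8 is a cyclopentadiene that must be kept cold. The fallback sets out from 6 and uses known reagent-controlled chemistry. Lithium enolate 7 is formed as in step 4, not silylated, and oxidised at −78 °C with an enantiopure (camphorylsulfonyl)oxaziridine (Davis asymmetric enolate hydroxylation). The reagent enantiomer is chosen for the (S)-alcohol, and the product is enriched by chiral-phase chromatography if needed. It comes back to the route at 10 and makes no compound outside the list (F0).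

Step 9 (dianion aldol): the alkoxide–enolate 19 may ring-open by retro-aldol or enolise poorly, and enal 18 is prone to Z-to-E isomerisation and 1,4-addition. The fallback sets out from 12 and changes to a protected mono-enolate. Me3SiCl and imidazole in DMF give (4S)-2-chloro-4-[(2Z)-oct-2-en-1-yl]-4-[(trimethylsilyl)oxy]cyclopent-2-en-1-one F1. LiN(i-Pr)2 (1.1 equiv) at −78 °C gives lithium (3S)-5-chloro-3-[(2Z)-oct-2-en-1-yl]-3-[(trimethylsilyl)oxy]cyclopenta-1,4-dien-1-olate F2, which adds to 18 to give the silyl-protected aldol adduct F3. Citric acid in MeOH removes the silyl group, and the sequence comes back to the route at 20.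

Step 10 (one-flask acetylation/elimination): the 7E/7Z ratio, the integrity of the 5Z alkene and complete acetylation of the hindered tertiary hydroxyl are all at stake in one operation. The fallback sets out from 20 and separates the two events. Methanesulfonyl chloride and Et3N in CH2Cl2 at −40 to 0 °C give the C7 methanesulfonate F4, which eliminates in the same flask. It comes back to the route at dienone alcohol 22, which is isolated here so that any 7Z isomer can be removed while the tertiary hydroxyl is still free. Acetylation of 22 (Ac2O, 4-(dimethylamino)pyridine, pyridine) as in the second stage of step 10 then gives 23.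

Further compounds
F0 | step 4 | none | none
F1 | step 9 | (4S)-2-chloro-4-[(2Z)-oct-2-en-1-yl]-4-[(trimethylsilyl)oxy]cyclopent-2-en-1-one | CCCCC/C=C\C[C@@]1(O[Si](C)(C)C)C=C(Cl)C(=O)C1
F2 | step 9 | lithium (3S)-5-chloro-3-[(2Z)-oct-2-en-1-yl]-3-[(trimethylsilyl)oxy]cyclopenta-1,4-dien-1-olate | [Li+].CCCCC/C=C\C[C@@]1(O[Si](C)(C)C)C=C(Cl)C([O-])=C1
F3 | step 9 | methyl (5Z)-7-{(5S)-3-chloro-5-[(2Z)-oct-2-en-1-yl]-2-oxo-5-[(trimethylsilyl)oxy]cyclopent-3-en-1-yl}-7-hydroxyhept-5-enoate | CCCCC/C=C\C[C@@]1(O[Si](C)(C)C)C=C(Cl)C(=O)C1C(O)/C=C\CCCC(=O)OC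
F4 | step 10 | methyl (5Z)-7-{(5S)-3-chloro-5-hydroxy-5-[(2Z)-oct-2-en-1-yl]-2-oxocyclopent-3-en-1-yl}-7-[(methylsulfonyl)oxy]hept-5-enoate | CCCCC/C=C\C[C@@]1(O)C=C(Cl)C(=O)C1C(OS(C)(=O)=O)/C=C\CCCC(=O)OC
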